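**Retrosynthetic overview**

1. Eritrichin 18 ⇐ per-benzylated ester 17; one global hydrogenolysis removes six aryl benzyl ethers and the benzyl ester last.
2. 17 ⇐ naphthoic acid 11 + α-diazo ester 15 by a new enantioselective carboxylic-acid O–H insertion, which forms the ester C–O bond and sets the single (R) stereocentre.
3. 11 ⇐ 4-naphthyl triflate 8 + arylboronic acid 9 (Suzuki); 8 ⇐ naphthol 7 ⇐ Stobbe half-ester 4 ⇐ aldehyde 1 + dimethyl succinate 2.
4. 15 ⇐ benzyl acetoacetate 12 + benzylic chloride 13 (C-alkylation, then deacylative diazo transfer).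
5. Ring order: the only ring made is the carboxyl-bearing ring of the naphthalene (step 2, annulated onto the catechol ring of 1); the three catechol rings are bought.

Assumption: 1, 2, 9, 12 and 13 are bought; which antipode of the chiral guanidine–amide G* (amino-acid-derived, e.g. pipecolic acid core, N,N′-dicyclohexylguanidine unit, 2,6-diisopropylanilide) gives the (R)-ester is fixed in a model run with 2-naphthoic acid, both antipodes being equally available.

**Step 1**
Reactants: 1 3,4-bis(benzyloxy)benzaldehyde; 2 dimethyl succinate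
Product: 4 (E)-4-[3,4-bis(benzyloxy)phenyl]-3-(methoxycarbonyl)but-3-enoic acid, via methyl 2-[3,4-bis(benzyloxy)phenyl]-5-oxotetrahydrofuran-3-carboxylate 3 (not isolated)
Conditions: NaOMe (2.2 equiv), MeOH, reflux; then 2 M HCl
Reagents that add atoms: none
Why: Stobbe condensation, in which the succinate enolate adds to the aldehyde, lactonises to paraconate 3 and opens by E1cB to the (E)-half-ester with the aryl group cis to CH2CO2H as the later ring closure needs.

**Step 2**
Reactants: 4 (E)-4-[3,4-bis(benzyloxy)phenyl]-3-(methoxycarbonyl)but-3-enoic acid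
Product: 7 methyl 6,7-bis(benzyloxy)-4-hydroxy-2-naphthoate, via acetic (E)-4-[3,4-bis(benzyloxy)phenyl]-3-(methoxycarbonyl)but-3-enoic anhydride 5 (not isolated), via methyl 4-acetoxy-6,7-bis(benzyloxy)-2-naphthoate 6 (not isolated)
Conditions: Ac2O, NaOAc, 140 °C; evaporate; then K2CO3 (0.5 equiv), MeOH–THF, rt
Reagents that add atoms: none
Why: Stobbe-type benzannulation (mixed anhydride, intramolecular Friedel–Crafts acylation para to the 3-benzyloxy group, enolisation and O-acetylation) followed by methanolysis of the aryl acetate, with benzyl ethers and the methyl ester untouched.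

**Step 3**
Reactants: 7 methyl 6,7-bis(benzyloxy)-4-hydroxy-2-naphthoate
Product: 8 methyl 6,7-bis(benzyloxy)-4-{[(trifluoromethyl)sulfonyl]oxy}-2-naphthoate
Conditions: Tf2O, pyridine, CH2Cl2, 0 °C
Reagents that add atoms: trifluoromethanesulfonic anhydride (Tf2O), O=S(=O)(OS(=O)(=O)C(F)(F)F)C(F)(F)F
Why: Simple O-sulfonylation of the only free hydroxyl gives the cross-coupling electrophile.

**Step 4**
Reactants: 8 methyl 6,7-bis(benzyloxy)-4-{[(trifluoromethyl)sulfonyl]oxy}-2-naphthoate; 9 3,4-bis(benzyloxy)phenylboronic acid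
Product: 10 methyl 6,7-bis(benzyloxy)-4-[3,4-bis(benzyloxy)phenyl]-2-naphthoate
Conditions: Pd(dppf)Cl2 (3 mol%), K3PO4, 1,4-dioxane/H2O (5:1), 90 °C
Reagents that add atoms: none
Why: Suzuki–Miyaura coupling of an aryl triflate with an electron-rich arylboronic acid forms the biaryl bond, and partial ester hydrolysis would be harmless because saponification follows.

**Step 5**
Reactants: 10 methyl 6,7-bis(benzyloxy)-4-[3,4-bis(benzyloxy)phenyl]-2-naphthoate
Product: 11 6,7-bis(benzyloxy)-4-[3,4-bis(benzyloxy)phenyl]-2-naphthoic acid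
Conditions: LiOH·H2O, THF/MeOH/H2O, 55 °C; then 1 M HCl
Reagents that add atoms: lithium hydroxide, [Li+].[OH-]
Why: Saponification of the only ester, with benzyl ethers inert to hydroxide.

**Step 6**
Reactants: 12 benzyl acetoacetate (1.5 equiv); 13 3,4-bis(benzyloxy)benzyl chloride
Product: 14 benzyl 2-[3,4-bis(benzyloxy)benzyl]-3-oxobutanoate (racemic)
Conditions: K2CO3, NaI (10 mol%), acetone, reflux
Reagents that add atoms: none
Why: Acetoacetic-ester C-alkylation with an activated benzylic halide under Finkelstein catalysis, excess 12 suppressing dialkylation.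

**Step 7**
Reactants: 14 benzyl 2-[3,4-bis(benzyloxy)benzyl]-3-oxobutanoate
Product: 15 benzyl 3-[3,4-bis(benzyloxy)phenyl]-2-diazopropanoate
Conditions: p-ABSA, DBU, MeCN, 0 °C → rt
Reagents that add atoms: 4-acetamidobenzenesulfonyl azide (p-ABSA), CC(=O)Nc1ccc(cc1)S(=O)(=O)N=[N+]=[N-]
Why: Regitz deacylative diazo transfer, in which the acetyl group activates the α-carbon and leaves as the N-acetylsulfonamide, gives the α-alkyl-α-diazo ester without strong base.

**Step 8**
Reactants: 11 6,7-bis(benzyloxy)-4-[3,4-bis(benzyloxy)phenyl]-2-naphthoic acid; 15 benzyl 3-[3,4-bis(benzyloxy)phenyl]-2-diazopropanoate (1.3 equiv, slow addition)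
Product: 17 benzyl (2R)-3-[3,4-bis(benzyloxy)phenyl]-2-({6,7-bis(benzyloxy)-4-[3,4-bis(benzyloxy)phenyl]-2-naphthoyl}oxy)propanoate, via 1-(benzyloxy)-3-[3,4-bis(benzyloxy)phenyl]-1-hydroxyprop-1-en-2-yl 6,7-bis(benzyloxy)-4-[3,4-bis(benzyloxy)phenyl]-2-naphthoate 16 (not isolated)
Conditions: Rh2(TPA)4 (1 mol%), chiral guanidine–amide G* (10 mol%), CH2Cl2, −40 °C; AcOH quench at −40 °C
Reagents that add atoms: none
Why: Proposed new method: a Rh(II)/chiral-guanidine relay O–H insertion in which the guanidinium salt of acid 11 traps the Rh2(TPA)4 carbene of the α-alkyl diazo ester 15 at oxygen faster than 1,2-hydride migration (bulky triphenylacetate ligands, −40 °C, highly nucleophilic ion-paired carboxylate), and the resulting enol(ate) 16 (drawn as the neutral enol), still hydrogen-bonded to the chiral guanidinium, is protonated on the Si face of C2 to set (R), so that the ester C–O bond and the stereocentre are made together; the closest known reaction type is the Rh(II)/chiral proton-shuttle (guanidine or phosphoric acid) catalysed asymmetric carboxylic-acid O–H insertion of α-aryl-α-diazo esters, which has not been shown for β-hydrogen-bearing α-alkyl diazo esters.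

**Step 9**
Reactants: 17 benzyl (2R)-3-[3,4-bis(benzyloxy)phenyl]-2-({6,7-bis(benzyloxy)-4-[3,4-bis(benzyloxy)phenyl]-2-naphthoyl}oxy)propanoate
Product: 18 eritrichin, (2R)-2-{[4-(3,4-dihydroxyphenyl)-6,7-dihydroxy-2-naphthoyl]oxy}-3-(3,4-dihydroxyphenyl)propanoic acid
Conditions: H2 (1 atm), 10% Pd/C, THF/MeOH (1:1), rt; filter under Ar; RP-C18 (H2O/MeCN, 0.1% HCO2H)
Reagents that add atoms: none
Why: Catalytic hydrogenolysis cleaves the six aryl benzyl ethers and the benzyl ester under neutral conditions, while the acyloxy-bearing stereocentre is homobenzylic and not enolised, so it is neither cleaved nor racemised, and the naphthalene is not reduced at 1 atm.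

**Compound list**

1 | 3,4-bis(benzyloxy)benzaldehyde | O=Cc1ccc(OCc2ccccc2)c(OCc2ccccc2)c1 | starting material
2 | dimethyl succinate | COC(=O)CCC(=O)OC | starting material
3 | methyl 2-[3,4-bis(benzyloxy)phenyl]-5-oxotetrahydrofuran-3-carboxylate (Stobbe paraconate lactone, racemic diastereomer mixture) | COC(=O)C1CC(=O)OC1c1ccc(OCc2ccccc2)c(OCc2ccccc2)c1 | intermediate
4 | (E)-4-[3,4-bis(benzyloxy)phenyl]-3-(methoxycarbonyl)but-3-enoic acid | COC(=O)/C(CC(=O)O)=C/c1ccc(OCc2ccccc2)c(OCc2ccccc2)c1 | intermediate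
5 | acetic (E)-4-[3,4-bis(benzyloxy)phenyl]-3-(methoxycarbonyl)but-3-enoic anhydride | COC(=O)/C(CC(=O)OC(C)=O)=C/c1ccc(OCc2ccccc2)c(OCc2ccccc2)c1 | intermediate
6 | methyl 4-acetoxy-6,7-bis(benzyloxy)-2-naphthoate | COC(=O)c1cc(OC(C)=O)c2cc(OCc3ccccc3)c(OCc3ccccc3)cc2c1 | intermediate
7 | methyl 6,7-bis(benzyloxy)-4-hydroxy-2-naphthoate | COC(=O)c1cc(O)c2cc(OCc3ccccc3)c(OCc3ccccc3)cc2c1 | intermediate
8 | methyl 6,7-bis(benzyloxy)-4-{[(trifluoromethyl)sulfonyl]oxy}-2-naphthoate | COC(=O)c1cc(OS(=O)(=O)C(F)(F)F)c2cc(OCc3ccccc3)c(OCc3ccccc3)cc2c1 | intermediate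
9 | 3,4-bis(benzyloxy)phenylboronic acid | OB(O)c1ccc(OCc2ccccc2)c(OCc2ccccc2)c1 | starting material
10 | methyl 6,7-bis(benzyloxy)-4-[3,4-bis(benzyloxy)phenyl]-2-naphthoate | COC(=O)c1cc(-c2ccc(OCc3ccccc3)c(OCc3ccccc3)c2)c2cc(OCc3ccccc3)c(OCc3ccccc3)cc2c1 | intermediate
11 | 6,7-bis(benzyloxy)-4-[3,4-bis(benzyloxy)phenyl]-2-naphthoic acid | OC(=O)c1cc(-c2ccc(OCc3ccccc3)c(OCc3ccccc3)c2)c2cc(OCc3ccccc3)c(OCc3ccccc3)cc2c1 | intermediate
12 | benzyl acetoacetate (benzyl 3-oxobutanoate) | CC(=O)CC(=O)OCc1ccccc1 | starting material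
13 | 3,4-bis(benzyloxy)benzyl chloride | ClCc1ccc(OCc2ccccc2)c(OCc2ccccc2)c1 | starting material
14 | benzyl 2-[3,4-bis(benzyloxy)benzyl]-3-oxobutanoate (racemic) | CC(=O)C(Cc1ccc(OCc2ccccc2)c(OCc2ccccc2)c1)C(=O)OCc1ccccc1 | intermediate
15 | benzyl 3-[3,4-bis(benzyloxy)phenyl]-2-diazopropanoate | [N-]=[N+]=C(Cc1ccc(OCc2ccccc2)c(OCc2ccccc2)c1)C(=O)OCc1ccccc1 | intermediate
16 | 1-(benzyloxy)-3-[3,4-bis(benzyloxy)phenyl]-1-hydroxyprop-1-en-2-yl 6,7-bis(benzyloxy)-4-[3,4-bis(benzyloxy)phenyl]-2-naphthoate (enol, geometry not defined) | OC(OCc1ccccc1)=C(Cc1ccc(OCc2ccccc2)c(OCc2ccccc2)c1)OC(=O)c1cc(-c2ccc(OCc3ccccc3)c(OCc3ccccc3)c2)c2cc(OCc3ccccc3)c(OCc3ccccc3)cc2c1 | intermediate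
17 | benzyl (2R)-3-[3,4-bis(benzyloxy)phenyl]-2-({6,7-bis(benzyloxy)-4-[3,4-bis(benzyloxy)phenyl]-2-naphthoyl}oxy)propanoate | O=C(O[C@H](Cc1ccc(OCc2ccccc2)c(OCc2ccccc2)c1)C(=O)OCc1ccccc1)c1cc(-c2ccc(OCc3ccccc3)c(OCc3ccccc3)c2)c2cc(OCc3ccccc3)c(OCc3ccccc3)cc2c1 | intermediate
18 | eritrichin, (2R)-2-{[4-(3,4-dihydroxyphenyl)-6,7-dihydroxy-2-naphthoyl]oxy}-3-(3,4-dihydroxyphenyl)propanoic acid | O=C(O[C@H](Cc1ccc(O)c(O)c1)C(=O)O)c1cc(-c2ccc(O)c(O)c2)c2cc(O)c(O)cc2c1 | target

**Step count**

Total steps: 9. Longest linear sequence: 7 (steps 1, 2, 3, 4, 5, 8, 9).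

**Three steps most likely to fail**

Step 8 (the proposed new step). The risks are 1,2-hydride migration of the carbene to benzyl (Z)-3-[3,4-bis(benzyloxy)phenyl]acrylate, and a racemic background insertion through the free acid that lowers the ee. The fallback uses known chemistry, sets out from acid 11 and comes back at 17. Purchased sodium (2R)-3-(3,4-dihydroxyphenyl)-2-hydroxypropanoate F3 (sodium danshensu, the natural (R) acid) is tribenzylated with BnBr and K2CO3 in DMF, which alkylates the two phenols and the carboxylate but not the secondary alcohol, to give benzyl (2R)-3-[3,4-bis(benzyloxy)phenyl]-2-hydroxypropanoate F4. Acid 11 is then esterified with F4 (EDC·HCl, cat. DMAP, CH2Cl2, 0 °C → rt); the C–O bond at the stereocentre is not touched, so (R) is retained and 17 is obtained.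

Step 2 (benzannulation). The risks are a low yield in hot acetic anhydride, a non-cyclising (Z)-half-ester, and losses in the telescoped deacetylation. The fallback sets out from half-ester 4 (with boronic acid 9), comes back at 10 and bypasses steps 2–4. Compound 4 is converted with EtSH, EDC·HCl and cat. DMAP (CH2Cl2, 0 °C) into the thioester methyl (E)-2-[3,4-bis(benzyloxy)benzylidene]-4-(ethylsulfanyl)-4-oxobutanoate F1. Liebeskind–Srogl coupling of F1 with 9 (Pd2(dba)3, tri-2-furylphosphine, CuTC, THF, 50 °C) gives the aryl ketone methyl (E)-2-[3,4-bis(benzyloxy)benzylidene]-4-[3,4-bis(benzyloxy)phenyl]-4-oxobutanoate F2. Acid-catalysed cyclodehydration of F2 (cat. p-TsOH, toluene, 80 °C; Bradsher-type intramolecular Friedel–Crafts hydroxyalkylation, then loss of water) closes the ring para to the 3-benzyloxy group and gives 10 with the 4-aryl group already in place.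

Step 9 (sevenfold debenzylation). The risks are incomplete cleavage as the polarity changes strongly during the reaction, and air oxidation of the hexaphenol on the catalyst or during isolation. The fallback sets out from 17 and comes back at the target 18 with no new intermediate. It replaces reductive hydrogenolysis by Lewis-acid dealkylation with a cation scavenger: BCl3 (excess) and pentamethylbenzene in CH2Cl2, −78 °C → rt, then MeOH quench. The benzyl cations are captured by pentamethylbenzene, so the catechol rings are not C-benzylated, and the α-carboxy secondary alkyl naphthoate cannot ionise and survives.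

**Further compounds**

F1 | step 2 | methyl (E)-2-[3,4-bis(benzyloxy)benzylidene]-4-(ethylsulfanyl)-4-oxobutanoate | COC(=O)/C(CC(=O)SCC)=C/c1ccc(OCc2ccccc2)c(OCc2ccccc2)c1
F2 | step 2 | methyl (E)-2-[3,4-bis(benzyloxy)benzylidene]-4-[3,4-bis(benzyloxy)phenyl]-4-oxobutanoate | COC(=O)/C(CC(=O)c1ccc(OCc2ccccc2)c(OCc2ccccc2)c1)=C/c1ccc(OCc2ccccc2)c(OCc2ccccc2)c1
F3 | step 8 | sodium (2R)-3-(3,4-dihydroxyphenyl)-2-hydroxypropanoate (sodium danshensu, bought for the fallback) | [Na+].[O-]C(=O)[C@H](O)Cc1ccc(O)c(O)c1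
F4 | step 8 | benzyl (2R)-3-[3,4-bis(benzyloxy)phenyl]-2-hydroxypropanoate | O[C@H](Cc1ccc(OCc2ccccc2)c(OCc2ccccc2)c1)C(=O)OCc1ccccc1
F0 | step 9 | none | none
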